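**Retrosynthetic overview**
1. End game: cleave the C15 methyl ester, install C17 by cross-coupling on a Δ7 enol triflate, syn-dihydroxylate Δ2 from the face opposite C19/C20, and exchange silyl for acetyl on O19.
2. Key disconnection: the 8-oxo decalin comes from an oxidative ring expansion of a (Z)-alkylidene trans-hydrindene. C10 shifts from C8 to C9, so C9 and the whole side chain are inserted and the five-membered ring becomes ring B.
3. The alkylidene comes from a Wittig reaction between a trans-hydrindenone and a C9–C15 phosphonium salt. C13 is set by copper-catalysed conjugate addition to methyl crotonate.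
4. The hydrindenone comes from ring-closing metathesis (ring A, Δ2) of a three-component adduct. The components are 2-methylcyclopentenone, an allylsilane made from isoprene monoxide (C3, C4, C18, C19) and allyl bromide (C1, C2).
5. Ring order: purchased five-membered ring, then ring A (metathesis), then ring B (five-to-six ring expansion).

Assumption: labdane numbering (C1–C20) is used for every intermediate, and compounds 1, 4, 5, 10 and 11 are taken as commercial.

**Step 1**
Reactants: 1 2-methyl-2-vinyloxirane (isoprene monoxide, racemic)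
Product: 2 (E)-4-[dimethyl(phenyl)silyl]-2-methylbut-2-en-1-ol
Conditions: PhMe2Si-Bpin (1.1 equiv), CuCl (5 mol%), NaOtBu (10 mol%), MeOH (2 equiv), THF, 0 °C
Reagents that add atoms: (dimethylphenylsilyl)boronic acid pinacol ester C[Si](C)(c1ccccc1)B1OC(C)(C)C(C)(C)O1
Why: Copper-catalysed allylic substitution of the SN2' type, in which the silylcopper species made from the silylboronate adds to the vinyl terminus anti to the epoxide C-O bond and opens the ring, giving the primary allylic alcohol mainly as the E alkene (the geometry is not relayed later) and creating no stereocentre.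

**Step 2**
Reactants: 2 (E)-4-[dimethyl(phenyl)silyl]-2-methylbut-2-en-1-ol
Product: 3 tert-butyl{[(E)-4-(dimethylphenylsilyl)-2-methylbut-2-en-1-yl]oxy}diphenylsilane
Conditions: t-BuPh2SiCl, imidazole, CH2Cl2, rt
Reagents that add atoms: tert-butyl(chloro)diphenylsilane CC(C)(C)[Si](Cl)(c1ccccc1)c1ccccc1
Why: Imidazole-promoted silylation of a primary alcohol, chosen because this bulky silyl ether survives MeLi, ylide, sulfonic acid and amide base and enlarges the CH2O arm for the facial bias needed in step 3.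

**Step 3**
Reactants: 3 tert-butyl{[(E)-4-(dimethylphenylsilyl)-2-methylbut-2-en-1-yl]oxy}diphenylsilane, 4 2-methylcyclopent-2-en-1-one, 5 allyl bromide
Product: 8 (2R,3R)-2-allyl-3-[(2R)-1-(tert-butyldiphenylsilyloxy)-2-methylbut-3-en-2-yl]-2-methylcyclopentan-1-one, via silyl enol ether 6 (not isolated), via lithium enolate 7 (not isolated)
Conditions: chiral BINOL-derived N-triflyl imidodiphosphorimidate acid (2 mol%), 3 (1.3 equiv), slow addition of 4, toluene, -60 °C; then THF, MeLi (1.05 equiv), 0 °C; then 5, DMPU, -78 to -20 °C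
Reagents that add atoms: none
Why: Proposed new method: the confined chiral acid is silylated by 3 and the resulting silylium ion pair activates enone 4 as a 1-silyloxyallyl cation inside the chiral anion pocket, the γ,γ-disubstituted allylsilane attacks one face of C5 through an open antiperiplanar transition state that places the large CH2OSi arm between C10 and H5 and the methyl between C10 and C6 (this sets C4 and C5 together, independent of E/Z purity), loss of the silyl group regenerates the silylium catalyst and leaves the regiodefined enol silane 6, whose lithium enolate 7 is allylated anti to the new tert-alkyl group to set C10, the closest known reaction types being the TiCl4-promoted Hosomi-Sakurai conjugate allylation of enones and the silylium/imidodiphosphorimidate-catalysed Mukaiyama-Michael and aldehyde allylation reactions.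

**Step 4**
Reactants: 8 (2R,3R)-2-allyl-3-[(2R)-1-(tert-butyldiphenylsilyloxy)-2-methylbut-3-en-2-yl]-2-methylcyclopentan-1-one
Product: 9 (3aR,4R,7aR)-4-[(tert-butyldiphenylsilyloxy)methyl]-4,7a-dimethyl-2,3,3a,4,7,7a-hexahydro-1H-inden-1-one
Conditions: second-generation Hoveyda-Grubbs catalyst (3 mol%), toluene, 60 °C
Reagents that add atoms: none
Why: Ring-closing metathesis of a terminal allyl/vinyl pair to an unstrained cyclohexene, driven by loss of ethene, closes ring A as the Δ2 olefin on the trans-disposed arms and touches no stereocentre.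

**Step 5**
Reactants: 10 1-bromo-3-methoxypropane, 11 methyl (E)-but-2-enoate
Product: 13 methyl (R)-6-methoxy-3-methylhexanoate, via Grignard reagent 12 (not isolated)
Conditions: Mg, Et2O; then 11, CuBr·SMe2 (1 mol%), Josiphos ligand (1.2 mol%, the enantiomer that gives Si-face attack), t-BuOMe, -75 °C; then water
Reagents that add atoms: none
Why: Copper/ferrocenyl-diphosphine-catalysed enantioselective conjugate addition of a primary alkyl Grignard reagent to an acyclic enoate, in which the ligand enantiomer that directs attack to the Si face of the β-carbon sets C13 as R.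

**Step 6**
Reactants: 13 methyl (R)-6-methoxy-3-methylhexanoate
Product: 14 (R)-6-bromo-3-methylhexanoic acid
Conditions: 48% aq. HBr, AcOH, reflux
Reagents that add atoms: hydrogen bromide Br
Why: Acid-mediated methyl ether cleavage, alcohol-to-bromide substitution and ester cleavage all occur by SN2 attack of bromide or acyl hydrolysis away from C13, so the stereocentre is untouched.

**Step 7**
Reactants: 14 (R)-6-bromo-3-methylhexanoic acid
Product: 15 [(4R)-5-carboxy-4-methylpentyl]triphenylphosphonium bromide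
Conditions: PPh3, MeCN, reflux
Reagents that add atoms: triphenylphosphine c1ccc(cc1)P(c1ccccc1)c1ccccc1
Why: SN2 quaternisation of triphenylphosphine by a primary bromide, the same way the commercial carboxyalkyl phosphonium salts are made.

**Step 8**
Reactants: 9 (3aR,4R,7aR)-4-[(tert-butyldiphenylsilyloxy)methyl]-4,7a-dimethyl-2,3,3a,4,7,7a-hexahydro-1H-inden-1-one, 15 [(4R)-5-carboxy-4-methylpentyl]triphenylphosphonium bromide
Product: 18 methyl (3R,6Z)-6-[(3aS,4R,7aR)-4-[(tert-butyldiphenylsilyloxy)methyl]-4,7a-dimethyl-2,3,3a,4,7,7a-hexahydro-1H-inden-1-ylidene]-3-methylhexanoate, via ylide carboxylate 16 (not isolated), via potassium carboxylate 17 (not isolated)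
Conditions: 15 (2.5 equiv), KOtBu (5 equiv), THF, 0 °C to reflux; then MeI, DMF, rt
Reagents that add atoms: iodomethane CI
Why: Wittig olefination in which the non-stabilised ylide carries its acid as an inert carboxylate (so it cannot acylate itself) and attacks the neopentyl cyclopentanone as ethylidene ylides do with 17-oxo steroids, giving mainly the Z alkene (the geometry is erased in step 9), after which the potassium carboxylate is esterified by SN2 on MeI.

**Step 9**
Reactants: 18 methyl (3R,6Z)-6-[(3aS,4R,7aR)-4-[(tert-butyldiphenylsilyloxy)methyl]-4,7a-dimethyl-2,3,3a,4,7,7a-hexahydro-1H-inden-1-ylidene]-3-methylhexanoate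
Product: 20 methyl (4R,5S,9S,10R,13R)-19-(tert-butyldiphenylsilyloxy)-8-oxo-17-norlabd-2-en-15-oate, via hydroxy iodane 19 (not isolated)
Conditions: PhI(OH)OTs (1.05 equiv), MeCN-H2O 9:1, 0 °C to rt
Reagents that add atoms: water O
Why: Semipinacol-type oxidative ring expansion of an exocyclic alkene by trivalent iodine (Wittig/ring-expansion sequence), in which iodine adds to the less substituted C9 and water to C8 of the most electron-rich alkene, reductive loss of PhI from 19 pulls the better-migrating fully substituted C10 from C8 to C9 with retention at C10 (as in D-homo rearrangements of steroids), and the sulfonic acid formed equilibrates the enolisable C9 to the equatorial side chain.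

**Step 10**
Reactants: 20 methyl (4R,5S,9S,10R,13R)-19-(tert-butyldiphenylsilyloxy)-8-oxo-17-norlabd-2-en-15-oate
Product: 22 methyl (4R,5S,9S,10R,13R)-19-(tert-butyldiphenylsilyloxy)-8-(trifluoromethylsulfonyloxy)-17-norlabda-2,7-dien-15-oate, via potassium enolate 21 (not isolated)
Conditions: KN(SiMe3)2 (1.1 equiv), THF, -78 °C; then Comins reagent, -78 °C; aq. NH4Cl
Reagents that add atoms: N-(5-chloropyridin-2-yl)bis(trifluoromethanesulfonimide) FC(F)(F)S(=O)(=O)N(c1ccc(Cl)cn1)S(=O)(=O)C(F)(F)F
Why: Kinetic deprotonation by a bulky amide base at the unhindered C7 methylene (C9 is tertiary and neopentyl, the ester is less acidic) followed by O-sulfonylation fixes the Δ7 regiochemistry and leaves C9 untouched.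

**Step 11**
Reactants: 22 methyl (4R,5S,9S,10R,13R)-19-(tert-butyldiphenylsilyloxy)-8-(trifluoromethylsulfonyloxy)-17-norlabda-2,7-dien-15-oate
Product: 24 methyl (4R,5S,9S,10R,13R)-19-acetoxy-8-(trifluoromethylsulfonyloxy)-17-norlabda-2,7-dien-15-oate, via primary alcohol 23 (not isolated)
Conditions: Bu4NF, AcOH, THF, rt; then Ac2O, pyridine, DMAP (cat.), rt
Reagents that add atoms: acetic anhydride CC(=O)OC(C)=O
Why: Buffered fluoride desilylation followed by DMAP-catalysed acylation in the same flask, both of which the alkenyl triflate and the methyl ester tolerate, with no stereocentre involved.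

**Step 12**
Reactants: 24 methyl (4R,5S,9S,10R,13R)-19-acetoxy-8-(trifluoromethylsulfonyloxy)-17-norlabda-2,7-dien-15-oate
Product: 25 methyl (2S,3R,4R,5S,9S,10R,13R)-19-acetoxy-2,3-dihydroxy-8-(trifluoromethylsulfonyloxy)-17-norlabd-7-en-15-oate
Conditions: OsO4 (3 mol%), N-methylmorpholine N-oxide (1.5 equiv), acetone-H2O, rt
Reagents that add atoms: N-methylmorpholine N-oxide C[N+]1([O-])CCOCC1; water O
Why: Upjohn syn-dihydroxylation, in which the electron-poor alkenyl triflate is inert and OsO4 adds to Δ2 from the face opposite the axial C20 methyl and the axial C19 arm, setting 2S and 3R (equatorial 2-OH, axial 3-OH).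

**Step 13**
Reactants: 25 methyl (2S,3R,4R,5S,9S,10R,13R)-19-acetoxy-2,3-dihydroxy-8-(trifluoromethylsulfonyloxy)-17-norlabd-7-en-15-oate
Product: 26 methyl (2S,3R,4R,5S,9R,10S,13R)-19-acetoxy-2,3-dihydroxylabd-7-en-15-oate
Conditions: Me4Sn (3 equiv), Pd(PPh3)4 (8 mol%), LiCl (3 equiv), DMF, 70 °C
Reagents that add atoms: tetramethylstannane C[Sn](C)(C)C
Why: Stille coupling of an alkenyl triflate under neutral conditions (LiCl-assisted oxidative addition to zerovalent palladium, methyl transfer from tin, reductive elimination) installs C17 without touching diol, acetate or ester and keeps the double bond at Δ7.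

**Step 14**
Reactants: 26 methyl (2S,3R,4R,5S,9R,10S,13R)-19-acetoxy-2,3-dihydroxylabd-7-en-15-oate
Product: 28 (2S,3R,4R,5S,9R,10S,13R)-19-acetoxy-2,3-dihydroxylabd-7-en-15-oic acid, via lithium carboxylate 27 (not isolated)
Conditions: LiI (8 equiv), pyridine, reflux; then 1 M HCl
Reagents that add atoms: none
Why: SN2 dealkylation of the unhindered methyl ester by iodide under non-hydrolytic conditions, which spares the acetate because its alkyl carbon C19 is neopentyl, while acyl migration to O3 is geometrically impossible (O3 and C19 are antiperiplanar).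

**Compound list**
1 | 2-methyl-2-vinyloxirane (racemic) | CC1(C=C)CO1 | starting material
2 | (E)-4-[dimethyl(phenyl)silyl]-2-methylbut-2-en-1-ol | OC/C(C)=C/C[Si](C)(C)c1ccccc1 | intermediate
3 | tert-butyl{[(E)-4-(dimethylphenylsilyl)-2-methylbut-2-en-1-yl]oxy}diphenylsilane | CC(C)(C)[Si](OC/C(C)=C/C[Si](C)(C)c1ccccc1)(c1ccccc1)c1ccccc1 | intermediate
4 | 2-methylcyclopent-2-en-1-one | CC1=CCCC1=O | starting material
5 | allyl bromide | C=CCBr | starting material
6 | dimethyl(phenyl)silyl enol ether of the conjugate adduct (C8=C10 enol ether; C4 and C5 set) | CC(C)(C)[Si](c1ccccc1)(c1ccccc1)OC[C@@](C=C)(C)[C@H]1CCC(O[Si](C)(C)c2ccccc2)=C1C | intermediate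
7 | lithium enolate from 6 | [Li+].CC(C)(C)[Si](c1ccccc1)(c1ccccc1)OC[C@@](C=C)(C)[C@H]1CCC([O-])=C1C | intermediate
8 | (2R,3R)-2-allyl-3-[(2R)-1-(tert-butyldiphenylsilyloxy)-2-methylbut-3-en-2-yl]-2-methylcyclopentan-1-one | CC(C)(C)[Si](c1ccccc1)(c1ccccc1)OC[C@@](C=C)(C)[C@H]1CCC(=O)[C@]1(C)CC=C | intermediate
9 | (3aR,4R,7aR)-4-[(tert-butyldiphenylsilyloxy)methyl]-4,7a-dimethyl-2,3,3a,4,7,7a-hexahydro-1H-inden-1-one (trans-fused; CH2O cis to the angular methyl) | CC(C)(C)[Si](c1ccccc1)(c1ccccc1)OC[C@@]1(C)[C@H]2CCC(=O)[C@]2(C)CC=C1 | intermediate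
10 | 1-bromo-3-methoxypropane | COCCCBr | starting material
11 | methyl (E)-but-2-enoate | C/C=C/C(=O)OC | starting material
12 | 3-methoxypropylmagnesium bromide | COCCC[Mg]Br | intermediate
13 | methyl (R)-6-methoxy-3-methylhexanoate | COCCC[C@@H](C)CC(=O)OC | intermediate
14 | (R)-6-bromo-3-methylhexanoic acid | BrCCC[C@@H](C)CC(=O)O | intermediate
15 | [(4R)-5-carboxy-4-methylpentyl]triphenylphosphonium bromide | [Br-].OC(=O)C[C@H](C)CCC[P+](c1ccccc1)(c1ccccc1)c1ccccc1 | intermediate
16 | potassium (R)-3-methyl-6-(triphenylphosphoranylidene)hexanoate | [K+].[O-]C(=O)C[C@H](C)CCC=P(c1ccccc1)(c1ccccc1)c1ccccc1 | intermediate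
17 | potassium salt of the (Z)-alkylidene acid | [K+].CC(C)(C)[Si](c1ccccc1)(c1ccccc1)OC[C@@]1(C)[C@H]2CC/C(=C/CC[C@@H](C)CC(=O)[O-])[C@]2(C)CC=C1 | intermediate
18 | methyl (3R,6Z)-6-[(3aS,4R,7aR)-4-[(tert-butyldiphenylsilyloxy)methyl]-4,7a-dimethyl-2,3,3a,4,7,7a-hexahydro-1H-inden-1-ylidene]-3-methylhexanoate | CC(C)(C)[Si](c1ccccc1)(c1ccccc1)OC[C@@]1(C)[C@H]2CC/C(=C/CC[C@@H](C)CC(=O)OC)[C@]2(C)CC=C1 | intermediate
19 | 8-hydroxy-9-[phenyl(tosyloxy)-λ3-iodanyl] adduct of 18 (C8 and C9 not defined) | CC(C)(C)[Si](c1ccccc1)(c1ccccc1)OC[C@@]1(C)[C@H]2CCC(O)(C(CC[C@@H](C)CC(=O)OC)I(OS(=O)(=O)c3ccc(C)cc3)c3ccccc3)[C@]2(C)CC=C1 | intermediate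
20 | methyl (4R,5S,9S,10R,13R)-19-(tert-butyldiphenylsilyloxy)-8-oxo-17-norlabd-2-en-15-oate | CC(C)(C)[Si](c1ccccc1)(c1ccccc1)OC[C@@]1(C)[C@H]2CCC(=O)[C@@H](CC[C@@H](C)CC(=O)OC)[C@]2(C)CC=C1 | intermediate
21 | potassium Δ7 enolate of 20 | [K+].CC(C)(C)[Si](c1ccccc1)(c1ccccc1)OC[C@@]1(C)[C@H]2CC=C([O-])[C@@H](CC[C@@H](C)CC(=O)OC)[C@]2(C)CC=C1 | intermediate
22 | methyl (4R,5S,9S,10R,13R)-19-(tert-butyldiphenylsilyloxy)-8-(trifluoromethylsulfonyloxy)-17-norlabda-2,7-dien-15-oate | CC(C)(C)[Si](c1ccccc1)(c1ccccc1)OC[C@@]1(C)[C@H]2CC=C(OS(=O)(=O)C(F)(F)F)[C@@H](CC[C@@H](C)CC(=O)OC)[C@]2(C)CC=C1 | intermediate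
23 | 19-hydroxy analogue of 22 | OC[C@@]1(C)[C@H]2CC=C(OS(=O)(=O)C(F)(F)F)[C@@H](CC[C@@H](C)CC(=O)OC)[C@]2(C)CC=C1 | intermediate
24 | methyl (4R,5S,9S,10R,13R)-19-acetoxy-8-(trifluoromethylsulfonyloxy)-17-norlabda-2,7-dien-15-oate | CC(=O)OC[C@@]1(C)[C@H]2CC=C(OS(=O)(=O)C(F)(F)F)[C@@H](CC[C@@H](C)CC(=O)OC)[C@]2(C)CC=C1 | intermediate
25 | methyl (2S,3R,4R,5S,9S,10R,13R)-19-acetoxy-2,3-dihydroxy-8-(trifluoromethylsulfonyloxy)-17-norlabd-7-en-15-oate | CC(=O)OC[C@@]1(C)[C@H]2CC=C(OS(=O)(=O)C(F)(F)F)[C@@H](CC[C@@H](C)CC(=O)OC)[C@]2(C)C[C@H](O)[C@@H]1O | intermediate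
26 | methyl (2S,3R,4R,5S,9R,10S,13R)-19-acetoxy-2,3-dihydroxylabd-7-en-15-oate | CC(=O)OC[C@@]1(C)[C@H]2CC=C(C)[C@@H](CC[C@@H](C)CC(=O)OC)[C@]2(C)C[C@H](O)[C@@H]1O | intermediate
27 | lithium salt of the target acid | [Li+].CC(=O)OC[C@@]1(C)[C@H]2CC=C(C)[C@@H](CC[C@@H](C)CC(=O)[O-])[C@]2(C)C[C@H](O)[C@@H]1O | intermediate
28 | (2S,3R,4R,5S,9R,10S,13R)-19-acetoxy-2,3-dihydroxylabd-7-en-15-oic acid (CNP0164890.1) | CC(=O)OC[C@@]1(C)[C@H]2CC=C(C)[C@@H](CC[C@@H](C)CC(=O)O)[C@]2(C)C[C@H](O)[C@@H]1O | target

**Total step count:** 14.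
**Longest linear sequence:** 11 steps (steps 1–4 and 8–14).

**Steps most likely to fail**

1. **Step 3 (the proposed new step).**
 - Risks: insufficient enantio- or diastereocontrol, Mukaiyama-Michael oligomerisation of 6 with activated 4, or ionisation of the allylic silyl ether.
 - The fallback sets out from 3, 4 and 5 and comes back at 8. Stoichiometric TiCl4 in CH2Cl2 at -78 °C (the classical Hosomi-Sakurai conjugate allylation, same open transition state for C4/C5) gives, after aqueous work-up, the racemic trans ketone F1. KH in THF followed by allyl bromide alkylates the more substituted enolate anti to the tert-alkyl group. This gives racemic 8, that is 8 together with its mirror image F2. Preparative supercritical-fluid chromatography on a chiral stationary phase then delivers 8.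

2. **Step 9 (ring expansion).**
 - Risks: migration of the C20 methyl to a free C8 cation, attack of the iodane on Δ2, or simple solvent capture at C9 instead of the 1,2-shift.
 - The fallback sets out from 18 and comes back at 20. N-bromosuccinimide (1.0 equiv) in aqueous acetone at 0 °C gives the Markovnikov bromohydrin F3 (OH on C8, Br on C9). AgBF4 with 2,6-di-tert-butylpyridine in CH2Cl2 abstracts the bromide and triggers the same C10 shift (halohydrin semipinacol rearrangement). Brief treatment with Et3N equilibrates C9 and gives 20.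

3. **Step 13 (methylation).**
 - Risk: slow transmetalation at a triflate flanked by the substituted C9, with competing reduction.
 - The fallback sets out from 25 and comes back at 26. 2,2-Dimethoxypropane with pyridinium tosylate gives the acetonide triflate F4. Iron-catalysed Kumada coupling (Fe(acac)3 5 mol%, MeMgBr, THF/NMP, -30 °C, a few minutes, esters tolerated) gives the acetonide alkene F5. 80% aqueous AcOH at 40 °C removes the acetonide and gives 26.

**Further compounds**
F1 | step 3 | racemic trans-3-[1-(tert-butyldiphenylsilyloxy)-2-methylbut-3-en-2-yl]-2-methylcyclopentan-1-one (enantiomer of the 8 series drawn) | CC(C)(C)[Si](c1ccccc1)(c1ccccc1)OC[C@@](C=C)(C)[C@H]1CCC(=O)[C@@H]1C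
F2 | step 3 | mirror image of 8, (2S,3S,2'S) | CC(C)(C)[Si](c1ccccc1)(c1ccccc1)OC[C@](C=C)(C)[C@@H]1CCC(=O)[C@@]1(C)CC=C
F3 | step 9 | 8-hydroxy-9-bromo adduct of 18 (C8 and C9 as formed by anti addition, not defined) | CC(C)(C)[Si](c1ccccc1)(c1ccccc1)OC[C@@]1(C)[C@H]2CCC(O)(C(Br)CC[C@@H](C)CC(=O)OC)[C@]2(C)CC=C1
F4 | step 13 | 2,3-O-isopropylidene derivative of 25 | CC(=O)OC[C@@]1(C)[C@H]2CC=C(OS(=O)(=O)C(F)(F)F)[C@@H](CC[C@@H](C)CC(=O)OC)[C@]2(C)C[C@@H]3OC(C)(C)O[C@@H]31
F5 | step 13 | 2,3-O-isopropylidene derivative of 26 | CC(=O)OC[C@@]1(C)[C@H]2CC=C(C)[C@@H](CC[C@@H](C)CC(=O)OC)[C@]2(C)C[C@@H]3OC(C)(C)O[C@@H]31
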